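All runs were generated by integration on assumed constants.

L is what we want from this flask, made by J + Q → L + G, while the other suspect, two J → Z, takes J without Q. Here Q stands barely above J.

in all of them: J 24 mM

| run | Q | remark | time |
|---|---|---|---|
| theta | 0.55 equiv | run made earlier |  |
| beta | 2.2 equiv | run made earlier |  |
| flask | 1.10 equiv |  | 10 min |

- theta (time / min: L / %, J / %, Z / %): 1.50: 39.0, 57.8, 3.9; 4.00: 50.9, 43.3, 6.0; 8.00: 53.6, 37.2, 9.5; 12.0: 53.8, 33.4, 12.0
- beta (time / min: L / %, J / %, Z / %): 1.00: 82.0, 15.4, 1.2; 2.00: 95.0, 4.2, 1.2; 5.00: 99.1, 0.2, 1.2; 12.0: 99.2, 0.1, 0.3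

(scatter of a reading: 0.5 percentage points)

- the L in the flask at 10 min, as a percentage of the J charged
- the J in the flask at 10 min, as a percentage of the J charged
- the Z in the flask at 10 min, as a percentage of the J charged
- concentration of Q at 10 min, in mM

- percent here means J units held: one Z counts as two
- on the list of suspects stand: J + Q -> L + G; 2 J -> Z

Let f and q be J and Q as fractions of the J charged, and write the rates of J use as a·f·q and s·f². The first beta reading, integrated with its Q excess, gives a = 1.15 min⁻¹. Late in the theta run L stands at 53.6 % and then 53.8 %, next to the 0.55 equiv of Q charged, so we take the Z gain there over the mean f²: s = 0.0502 min⁻¹, a rough reading of a small gain.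

Now compare the two at one moment: side over main is ρ·f/q, where ρ = s/a = 0.0434 is the side ratio, a selectivity factor. At the start of the flask that comparison is 0.0395.

Then the drift. Each main turn takes one J and one Q, so q stays near f + e, where e = 0.100 is the excess of Q over J, the limiting reagent. Summing the comparison over the fall of J, our own reckoning gives Z ≈ ρ(1 − e·ln((1 + e)/e)) = 3.30 %.

The forecast gives L 93.7 %, J 3.3 %, Z 3 % and Q 3.9 mM, holding that “Z follows second order in J”. Our Z lies above its figure but below its high end.

The flask gives L 93.7 %, J 3.42 %, Z 2.89 % and Q 3.91 mM, each inside the forecast's range.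

    J + Q → L + G (k = 46.0 M⁻¹ min⁻¹)
    2 J → Z (k = 0.940 M⁻¹ min⁻¹)

In the flask both steps ran early: half of the turnover up to 10 min was done by 0.710 min on the main step and by 0.547 min on the side step. At 5.00 min, with J at 9.74 % and Q at 20.5 % of its charge, ρ·f/q had moved from 0.0395 to 0.0188, and Z went from 2.81 % to 2.89 % by 10.0 min. For a neighbouring flask with 2.80 equiv of Q, the same sum gives 0.889 %, and its Z stands at 0.826 %.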